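**Strategy.** The naphthol is cut through ring D (C4a', C5'–C8', C8a'). Its peri-related C4'–OH and C5'–OMe are what the "ortho" orientation of a 1-alkoxydiene/enone cycloaddition delivers, so one Diels–Alder reaction of 1-methoxycyclohexa-1,3-diene with a para-quinol forms C4a'–C5' and C8'–C8a' and closes ring D as an ethano-bridged cyclohexene. The precursor is the dearomatised form of a plain 4-substituted phenol, a 4-hydroxycyclohexa-2,5-dienone carrying the finished cis-tetralin (C1 oxygen as a pivalate, C4 methine set earlier by hydrogenation of an unhindered phenyl alkene). Loss of water then aromatises ring C (C1'–C4', C4a', C8a') and loss of ethylene aromatises ring D.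

Key step: step 8

Remarks on the chemistry (assumptions):
- Locants: tetralin C1 is the carbinol carbon, C4 the diaryl methine, C5 the methoxy carbon; naphthyl atoms are primed. The target is (1S,4S), with the two tetralin substituents cis.
- The C1 oxygen is carried as a pivalate rather than a silyl ether. The acyloxy group deactivates C1–H in the benzylic oxidation (step 3), tolerates the acid of step 9 and the heat of step 10, and is bulky enough to steer step 6.
- Technical-grade 1-methoxycyclohexa-1,3-diene (containing the 1,4-isomer) is assumed usable in excess.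

**Step 1**
Reactants: 1 5-methoxy-1-tetralone
Product: 2 (1S)-5-methoxy-1,2,3,4-tetrahydronaphthalen-1-ol
Conditions: (R)-1-methyl-3,3-diphenyl-tetrahydro-1H,3H-pyrrolo[1,2-c][1,3,2]oxazaborole ((R)-Me-CBS, 10 mol%), BH3·SMe2, THF, 0 °C; MeOH quench
Reagents that add atoms: none
Why: Corey–Bakshi–Shibata reduction, in which the ketone binds the oxazaborolidine with the arene as the large group and hydride is delivered from the coordinated borane to one carbonyl face, the (R)-catalyst giving the (S)-carbinol as it does with 1-tetralone.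

**Step 2**
Reactants: 2 (1S)-5-methoxy-1,2,3,4-tetrahydronaphthalen-1-ol
Product: 3 (1S)-5-methoxy-1,2,3,4-tetrahydronaphthalen-1-yl pivalate
Conditions: PivCl, pyridine, DMAP (cat.), CH2Cl2, 0 °C → rt
Reagents that add atoms: pivaloyl chloride, CC(C)(C)C(Cl)=O
Why: DMAP-catalysed O-acylation of a secondary alcohol, which leaves the C1–O bond untouched and therefore retains configuration.

**Step 3**
Reactants: 3 (1S)-5-methoxy-1,2,3,4-tetrahydronaphthalen-1-yl pivalate
Product: 4 (1S)-5-methoxy-4-oxo-1,2,3,4-tetrahydronaphthalen-1-yl pivalate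
Conditions: DDQ (2.5 equiv), AcOH/H2O, 80 °C
Reagents that add atoms: water, O
Why: DDQ benzylic oxidation by hydride abstraction, in which the C4 cation is stabilised by the ortho methoxy group, is trapped by water and the resulting benzylic alcohol is oxidised on to the aryl ketone, whereas C1–H is deactivated by its acyloxy group and lies meta to the methoxy group, so the ester and the C1 configuration should persist.

**Step 4**
Reactants: 4 (1S)-5-methoxy-4-oxo-1,2,3,4-tetrahydronaphthalen-1-yl pivalate
Product: 5 (1S)-5-methoxy-4-[(trifluoromethanesulfonyl)oxy]-1,2-dihydronaphthalen-1-yl pivalate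
Conditions: KN(SiMe3)2, THF, −78 °C; then PhNTf2, −78 → 0 °C
Reagents that add atoms: N-phenylbis(trifluoromethanesulfonimide), O=S(=O)(N(c1ccccc1)S(=O)(=O)C(F)(F)F)C(F)(F)F
Why: Enol triflate formation, since the ketone can enolise only towards C3 and the potassium enolate is O-sulfonylated, while the pivalate has no α-hydrogen and is inert to the amide base at −78 °C.

**Step 5**
Reactants: 5 (1S)-5-methoxy-4-[(trifluoromethanesulfonyl)oxy]-1,2-dihydronaphthalen-1-yl pivalate; 6 (4-hydroxyphenyl)boronic acid
Product: 7 (1S)-4-(4-hydroxyphenyl)-5-methoxy-1,2-dihydronaphthalen-1-yl pivalate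
Conditions: PdCl2(dppf) (5 mol%), K3PO4, 1,4-dioxane/H2O, 70 °C
Reagents that add atoms: none
Why: Suzuki–Miyaura coupling (oxidative addition of the vinyl triflate to zerovalent palladium, transmetalation from the boronate, reductive elimination), which tolerates the free phenol and the hindered pivalate under aqueous phosphate.

**Step 6**
Reactants: 7 (1S)-4-(4-hydroxyphenyl)-5-methoxy-1,2-dihydronaphthalen-1-yl pivalate
Product: 8 (1S,4S)-4-(4-hydroxyphenyl)-5-methoxy-1,2,3,4-tetrahydronaphthalen-1-yl pivalate (cis)
Conditions: H2 (1–3 atm), 5% Pt/C, EtOAc, rt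
Reagents that add atoms: none
Why: Heterogeneous syn-hydrogenation under substrate control, in which the C1 pivaloyloxy group (pseudoaxial in the half-chair to avoid the peri C8–H) screens one face of the C3=C4 bond so that hydrogen arrives from the other face and the aryl group ends cis to the ester, setting C4 as S; platinum is chosen because it saturates the styrenic alkene without hydrogenolysing the benzylic ester.

**Step 7**
Reactants: 8 (1S,4S)-4-(4-hydroxyphenyl)-5-methoxy-1,2,3,4-tetrahydronaphthalen-1-yl pivalate
Product: 10 (1S,4R)-4-(1-hydroxy-4-oxocyclohexa-2,5-dien-1-yl)-5-methoxy-1,2,3,4-tetrahydronaphthalen-1-yl pivalate, via para-peroxyquinol 9 (not isolated)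
Conditions: KHSO5 (as 2KHSO5·KHSO4·K2SO4, excess), NaHCO3, MeCN/H2O, rt; then Me2S
Reagents that add atoms: potassium peroxymonosulfate (source of singlet dioxygen), [K+].[O-]S(=O)(=O)OO
Why: Singlet-oxygen dearomatisation of a para-alkylphenol, in which singlet dioxygen released from peroxymonosulfate in bicarbonate buffer adds across C1/C4 of the phenol(ate) to give the para-hydroperoxy dienone 9 that dimethyl sulfide reduces to the quinol; no phenoxenium-type intermediate is formed, so the benzylic methine cannot be lost to a quinone methide and C4 keeps its configuration (its descriptor changes to R only through priorities; the quinol carbon is not stereogenic).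

**Step 8**
Reactants: 10 (1S,4R)-4-(1-hydroxy-4-oxocyclohexa-2,5-dien-1-yl)-5-methoxy-1,2,3,4-tetrahydronaphthalen-1-yl pivalate; 11 1-methoxycyclohexa-1,3-diene
Product: 12 (1S,4R)-4-(1-hydroxy-5-methoxy-4-oxo-1,4,4a,5,8,8a-hexahydro-5,8-ethanonaphthalen-1-yl)-5-methoxy-1,2,3,4-tetrahydronaphthalen-1-yl pivalate (mixture of stereoisomers at the new centres)
Conditions: 11 (6 equiv), PhMe, 105 °C, sealed tube, K2CO3 (solid, trace), BHT (trace)
Reagents that add atoms: none
Why: Concerted, suprafacial normal-demand [4+2] cycloaddition between the diene HOMO (raised by the methoxy group) and the enone LUMO of the cross-conjugated dienone, the closest precedents being additions of 1-alkoxycyclohexa-1,3-dienes to quinones and of dienes to para-quinols. Ring D closes intermolecularly by forming C4a'–C5' and C8'–C8a' in the same event, as a cyclohexene embedded in a bicyclo[2.2.2]octene. The only selectivity needed is regiochemical: the unsubstituted diene terminus (largest HOMO coefficient) bonds to the enone β-carbon C8a' and the methoxy-bearing terminus to the α-carbon C4a', an orientation reinforced sterically because the more substituted terminus then avoids the quaternary carbinol carbon, and this places OMe on C5' peri to the C4' oxygen. The new centres (C4a', C5', C8', C8a' and the now stereogenic C1') are not controlled beyond the cis ring fusion imposed by suprafacial addition and need not be, since steps 9 and 10 erase all of them, and the two enone double bonds of 10 converge on the same naphthol. Mono-addition is secured because the remaining enone of 12 is flanked by the new bicycle, and the trace of base keeps the acid-sensitive enol ether intact.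

**Step 9**
Reactants: 12 (1S,4R)-4-(1-hydroxy-5-methoxy-4-oxo-1,4,4a,5,8,8a-hexahydro-5,8-ethanonaphthalen-1-yl)-5-methoxy-1,2,3,4-tetrahydronaphthalen-1-yl pivalate
Product: 13 (1S,4S)-4-(4-hydroxy-5-methoxy-5,8-dihydro-5,8-ethanonaphthalen-1-yl)-5-methoxy-1,2,3,4-tetrahydronaphthalen-1-yl pivalate (two bridgehead diastereomers)
Conditions: p-TsOH·H2O (10 mol%), PhMe, 60 °C
Reagents that add atoms: none
Why: Acid-catalysed dehydrative aromatisation of a γ-hydroxy enone, in which enolisation of the C4' ketone towards C4a' gives a cyclohexadienol (an arene hydrate) that ionises at C1' and loses the C8a' ring proton, so elimination runs into ring C and not towards the tetralin methine, while the bridgehead C5'–OMe cannot β-eliminate (Bredt's rule) and the pivalate tolerates catalytic sulfonic acid.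

**Step 10**
Reactants: 13 (1S,4S)-4-(4-hydroxy-5-methoxy-5,8-dihydro-5,8-ethanonaphthalen-1-yl)-5-methoxy-1,2,3,4-tetrahydronaphthalen-1-yl pivalate
Product: 14 (1S,4S)-4-(4-hydroxy-5-methoxynaphthalen-1-yl)-5-methoxy-1,2,3,4-tetrahydronaphthalen-1-yl pivalate
Conditions: Ph2O (degassed), 230–250 °C, argon
Reagents that add atoms: none
Why: Alder–Rickert cycloreversion, in which the bicyclo[2.2.2]octadiene (C6'=C7' plus the aromatic C4a'=C8a' bond) extrudes ethylene in a thermal retro-[4+2] that irreversibly makes ring D aromatic and erases the bridgehead centres, the ester, aryl ethers and both tetralin centres being thermally inert in this range.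

**Step 11**
Reactants: 14 (1S,4S)-4-(4-hydroxy-5-methoxynaphthalen-1-yl)-5-methoxy-1,2,3,4-tetrahydronaphthalen-1-yl pivalate
Product: 15 (1S,4S)-4-(4-hydroxy-5-methoxynaphthalen-1-yl)-5-methoxy-1,2,3,4-tetrahydronaphthalen-1-ol
Conditions: iBu2AlH (4 equiv), CH2Cl2, −78 → 0 °C; aq. KNaC4H4O6 work-up
Reagents that add atoms: none
Why: Reductive cleavage of the pivalate by the aluminium hydride at low temperature, with the naphthol merely deprotonated and the C1–O bond never broken, so both stereocentres are retained.

**Compound list**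
1 | 5-methoxy-1-tetralone (5-methoxy-3,4-dihydronaphthalen-1(2H)-one) | COc1cccc2c1CCCC2=O | starting material
2 | (1S)-5-methoxy-1,2,3,4-tetrahydronaphthalen-1-ol | COc1cccc2c1CCC[C@@H]2O | intermediate
3 | (1S)-5-methoxy-1,2,3,4-tetrahydronaphthalen-1-yl pivalate | COc1cccc2c1CCC[C@@H]2OC(=O)C(C)(C)C | intermediate
4 | (1S)-5-methoxy-4-oxo-1,2,3,4-tetrahydronaphthalen-1-yl pivalate | COc1cccc2c1C(=O)CC[C@@H]2OC(=O)C(C)(C)C | intermediate
5 | (1S)-5-methoxy-4-[(trifluoromethanesulfonyl)oxy]-1,2-dihydronaphthalen-1-yl pivalate | COc1cccc2c1C(OS(=O)(=O)C(F)(F)F)=CC[C@@H]2OC(=O)C(C)(C)C | intermediate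
6 | (4-hydroxyphenyl)boronic acid | OB(O)c1ccc(O)cc1 | starting material
7 | (1S)-4-(4-hydroxyphenyl)-5-methoxy-1,2-dihydronaphthalen-1-yl pivalate | COc1cccc2c1C(c1ccc(O)cc1)=CC[C@@H]2OC(=O)C(C)(C)C | intermediate
8 | (1S,4S)-4-(4-hydroxyphenyl)-5-methoxy-1,2,3,4-tetrahydronaphthalen-1-yl pivalate (cis) | COc1cccc2c1[C@H](c1ccc(O)cc1)CC[C@@H]2OC(=O)C(C)(C)C | intermediate
9 | (1S,4R)-4-(1-hydroperoxy-4-oxocyclohexa-2,5-dien-1-yl)-5-methoxy-1,2,3,4-tetrahydronaphthalen-1-yl pivalate (para-peroxyquinol, not isolated) | COc1cccc2c1[C@H](C1(OO)C=CC(=O)C=C1)CC[C@@H]2OC(=O)C(C)(C)C | intermediate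
10 | (1S,4R)-4-(1-hydroxy-4-oxocyclohexa-2,5-dien-1-yl)-5-methoxy-1,2,3,4-tetrahydronaphthalen-1-yl pivalate (para-quinol, key-step precursor) | COc1cccc2c1[C@H](C1(O)C=CC(=O)C=C1)CC[C@@H]2OC(=O)C(C)(C)C | intermediate
11 | 1-methoxycyclohexa-1,3-diene | COC1=CC=CCC1 | starting material
12 | (1S,4R)-4-(1-hydroxy-5-methoxy-4-oxo-1,4,4a,5,8,8a-hexahydro-5,8-ethanonaphthalen-1-yl)-5-methoxy-1,2,3,4-tetrahydronaphthalen-1-yl pivalate (Diels–Alder adduct, new centres unassigned) | COc1cccc2c1[C@H](C3(O)C=CC(=O)C4C3C5C=CC4(OC)CC5)CC[C@@H]2OC(=O)C(C)(C)C | intermediate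
13 | (1S,4S)-4-(4-hydroxy-5-methoxy-5,8-dihydro-5,8-ethanonaphthalen-1-yl)-5-methoxy-1,2,3,4-tetrahydronaphthalen-1-yl pivalate (bridgeheads unassigned) | COc1cccc2c1[C@H](c3ccc(O)c4c3C5C=CC4(OC)CC5)CC[C@@H]2OC(=O)C(C)(C)C | intermediate
14 | (1S,4S)-4-(4-hydroxy-5-methoxynaphthalen-1-yl)-5-methoxy-1,2,3,4-tetrahydronaphthalen-1-yl pivalate | COc1cccc2c1[C@H](c1ccc(O)c3c(OC)cccc13)CC[C@@H]2OC(=O)C(C)(C)C | intermediate
15 | (1S,4S)-4-(4-hydroxy-5-methoxynaphthalen-1-yl)-5-methoxy-1,2,3,4-tetrahydronaphthalen-1-ol | COc1cccc2c1[C@H](c1ccc(O)c3c(OC)cccc13)CC[C@@H]2O | target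

**Step count.** Total: 11 steps. Longest linear sequence: 11 steps (1 to 15); 6 and 11 are purchased.

**Steps most likely to fail**

Step 8 (key cycloaddition). The addition may be too slow at the enone β-carbon, which sits next to the quaternary carbinol carbon, so that dimerisation or isomerisation of the diene, or slow thermal decay of the quinol, wins. The fallback gives up the annulation and brings rings C and D in as a preformed naphthalene. It sets out from enol triflate 5. Commercial 8-methoxynaphthalen-1-ol is brominated para to the hydroxyl (NBS, MeCN, 0 °C) to 4-bromo-8-methoxynaphthalen-1-ol F1, benzylated (BnBr, K2CO3, DMF) to 1-(benzyloxy)-4-bromo-8-methoxynaphthalene F2, and converted by Miyaura borylation (B2pin2, PdCl2(dppf), KOAc, dioxane, 90 °C) into 2-[4-(benzyloxy)-5-methoxynaphthalen-1-yl]-4,4,5,5-tetramethyl-1,3,2-dioxaborolane F3. Suzuki–Miyaura coupling of F3 with 5 (Pd(OAc)2/SPhos, K3PO4, PhMe/H2O) should give (1S)-4-[4-(benzyloxy)-5-methoxynaphthalen-1-yl]-5-methoxy-1,2-dihydronaphthalen-1-yl pivalate F4. Hydrogenation over Pd/C in EtOAc (anti to the pivalate, with the aryl benzyl ether cleaved far faster than the secondary benzylic ester) comes back to the route at 14. The price is hydrogenation of a much more hindered alkene.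

Step 9 (acid aromatisation). Before the ketone enolises, the acid may divert the adduct. The possible diversions are cleavage of the C4a'–C5' bond of the β-methoxy ketone, a 1,2-shift or loss of the cation-stabilised tetralinyl group from the carbinol carbon, and ionisation of the benzylic ester. The fallback enolises under basic silylating conditions first and sets out from 12. TMSOTf/Et3N (CH2Cl2, 0 °C) should give the bis(trimethylsilyl) dienol ether F5, an arene-hydrate ether. With a catalytic excess of TMSOTf or on gentle warming, F5 loses trimethylsilanol across C1'–C8a' to give the aryl trimethylsilyl ether F6. Methanolysis (K2CO3, MeOH) comes back to the route at 13.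

Step 10 (ethylene extrusion). Cycloreversion to a naphthalene gains less aromatic stabilisation than cycloreversion to a benzene, so it may need temperatures at which the free naphthol or the benzylic ester begin to degrade. The fallback raises the driving force by running the cycloreversion at the quinol oxidation level and sets out from 13. Ring C is dearomatised again with singlet oxygen (KHSO5, NaHCO3, MeCN/H2O) to the bicyclic para-peroxyquinol F7, and Me2S reduces it to the bicyclic para-quinol F8. In F8 ring D becomes a full benzene ring on loss of ethylene, which should therefore occur at much lower temperature (refluxing toluene or xylene) and give the naphthalenone quinol F9. Reductive aromatisation of this para-quinol with Zn/AcOH comes back to the route at 14.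

**Further compounds**
F1 | step 8 | 4-bromo-8-methoxynaphthalen-1-ol | COc1cccc2c(Br)ccc(O)c12
F2 | step 8 | 1-(benzyloxy)-4-bromo-8-methoxynaphthalene | COc1cccc2c(Br)ccc(OCc3ccccc3)c12
F3 | step 8 | 2-[4-(benzyloxy)-5-methoxynaphthalen-1-yl]-4,4,5,5-tetramethyl-1,3,2-dioxaborolane | COc1cccc2c(B3OC(C)(C)C(C)(C)O3)ccc(OCc3ccccc3)c12
F4 | step 8 | (1S)-4-[4-(benzyloxy)-5-methoxynaphthalen-1-yl]-5-methoxy-1,2-dihydronaphthalen-1-yl pivalate | COc1cccc2c1C(c1ccc(OCc3ccccc3)c3c(OC)cccc13)=CC[C@@H]2OC(=O)C(C)(C)C
F5 | step 9 | (1S,4R)-4-[5-methoxy-1,4-bis(trimethylsilyloxy)-1,5,8,8a-tetrahydro-5,8-ethanonaphthalen-1-yl]-5-methoxy-1,2,3,4-tetrahydronaphthalen-1-yl pivalate | COc1cccc2c1[C@H](C3(O[Si](C)(C)C)C=CC(O[Si](C)(C)C)=C4C3C5C=CC4(OC)CC5)CC[C@@H]2OC(=O)C(C)(C)C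
F6 | step 9 | (1S,4S)-4-[5-methoxy-4-(trimethylsilyloxy)-5,8-dihydro-5,8-ethanonaphthalen-1-yl]-5-methoxy-1,2,3,4-tetrahydronaphthalen-1-yl pivalate | COc1cccc2c1[C@H](c3ccc(O[Si](C)(C)C)c4c3C5C=CC4(OC)CC5)CC[C@@H]2OC(=O)C(C)(C)C
F7 | step 10 | (1S,4R)-4-(1-hydroperoxy-5-methoxy-4-oxo-1,4,5,8-tetrahydro-5,8-ethanonaphthalen-1-yl)-5-methoxy-1,2,3,4-tetrahydronaphthalen-1-yl pivalate | COc1cccc2c1[C@H](C3(OO)C=CC(=O)C4=C3C5C=CC4(OC)CC5)CC[C@@H]2OC(=O)C(C)(C)C
F8 | step 10 | (1S,4R)-4-(1-hydroxy-5-methoxy-4-oxo-1,4,5,8-tetrahydro-5,8-ethanonaphthalen-1-yl)-5-methoxy-1,2,3,4-tetrahydronaphthalen-1-yl pivalate | COc1cccc2c1[C@H](C3(O)C=CC(=O)C4=C3C5C=CC4(OC)CC5)CC[C@@H]2OC(=O)C(C)(C)C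
F9 | step 10 | (1S,4R)-4-(1-hydroxy-5-methoxy-4-oxo-1,4-dihydronaphthalen-1-yl)-5-methoxy-1,2,3,4-tetrahydronaphthalen-1-yl pivalate | COc1cccc2c1[C@H](C3(O)C=CC(=O)c4c(OC)cccc43)CC[C@@H]2OC(=O)C(C)(C)C
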